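The 1,2-dioxane (O1–O2–C3–C4–C5–C6) is read as a cyclobutene whose C3=C6 bond has taken up two oxygen atoms. Ozonolysis of (R)-5-(cyclobut-1-enyl)pentan-2-ol expands the carbocycle by two atoms in one operation. The side-chain hydroxyl captures the C6 carbonyl oxide, the hydroperoxide closes on the C3 aldehyde, and a spiro peroxyketal with a C3 hemiacetal results. Both C–O termini are then cation precursors. The C10 carbinol relays its configuration through the anomeric spiro centre to C3 and C2, and C3 directs axial methyl delivery to C6. The spent carbinol becomes the C10 methylidene carbon, where a Suzuki coupling attaches the cyclohexanol made by Sharpless epoxidation.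

Key step: step 3

Remark on locants (target numbering, used for all intermediates): C1 is the ester carbonyl and C2 its α-carbon. C3–C6 are the dioxane carbons, with O2 on C3 and O1 on C6. C7–C9 are the chain, C10 the chain methylidene-bearing carbon, C11–C12 the next two chain carbons, C13 the carbinol carbon and C14 the ring methylidene-bearing carbon. Ring A is the 1,2-dioxane, ring B the temporary oxane, ring C the cyclohexane.

Step 1
Reactants: 1 cyclobutanone
Product: 3 cyclobut-1-en-1-yl trifluoromethanesulfonate, via lithium cyclobut-1-en-1-olate 2 (not isolated)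
Conditions: LiN(iPr)2, THF, −78 °C; then PhNTf2, −78 → 0 °C
Reagents that add atoms: N-phenylbis(trifluoromethanesulfonimide), O=S(=O)(N(c1ccccc1)S(=O)(=O)C(F)(F)F)C(F)(F)F
Why: Kinetic deprotonation and O-sulfonylation of the enolate (enol triflate formation) give the cyclobutenyl electrophile without opening the strained ring; no stereocentre is formed.

Step 2
Reactants: 4 (2R)-pent-4-en-2-ol; 3 cyclobut-1-en-1-yl trifluoromethanesulfonate
Product: 6 (2R)-5-(cyclobut-1-en-1-yl)pentan-2-ol, via bis-9-BBN adduct 5 (not isolated)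
Conditions: 9-BBN-H (2.2 equiv), THF, 0 °C → rt; then 3, PdCl2(dppf) (5 mol%), aq. K3PO4, THF–DMF, rt
Reagents that add atoms: none
Why: Anti-Markovnikov hydroboration of the terminal alkene (the hydroxyl is parked as its borinate) and B-alkyl Suzuki–Miyaura coupling with the enol triflate form C6–C7, and the chiral-pool (R)-carbinol C10 is not touched.

Step 3
Reactants: 6 (2R)-5-(cyclobut-1-en-1-yl)pentan-2-ol
Product: 9 (6S,8R)-8-methyl-1,2,7-trioxaspiro[5.5]undecan-3-ol (C3 anomers), via carbonyl oxide 7 (not isolated), via hydroperoxy-oxane aldehyde 8 (not isolated)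
Conditions: O3, CH2Cl2 (0.02 M), −78 °C; Ar purge; then camphorsulfonic acid (5 mol%), −78 → 0 °C
Reagents that add atoms: ozone, [O-][O+]=O
Why: Ozone adds to the only C=C bond and the primary ozonide cleaves by the Criegee pathway so that alkyl-bearing C6 becomes the carbonyl oxide and C3 the aldehyde; the C10 hydroxyl then adds to the carbonyl oxide carbon and the resulting α-alkoxy hydroperoxide adds to the aldehyde, so the C3–C6 bond of the four-membered ring is replaced by C3–O2–O1–C6. The closest known reaction type is the ozonolysis of cycloalkenes in alcohols, in which an α-alkoxy hydroperoxide forms and closes on the second carbonyl group to a cyclic peroxyhemiacetal. Ring B closes by 6-exo-trig attack of the hydroxyl oxygen on C6, and ring A closes by 6-exo-trig attack of the hydroperoxide oxygen on the C3 carbonyl. The spiro centre C6 is set under thermodynamic control in the acid equilibration, because two axial C6–O bonds (double anomeric effect) together with an equatorial methyl at (R)-C10 are only compatible with (6S), whereas C3 stays an anomeric mixture that is erased in step 6. The step needs regioselective ozonide cleavage and capture of the carbonyl oxide by the hydroxyl rather than by the tethered aldehyde; the donor alkyl group on C6 and the six-membered capture should favour both, and the isomeric bicyclic ozonide should be drawn into the same spiroketal by acid ionisation at its tertiary carbon.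

Step 4
Reactants: 9 (6S,8R)-8-methyl-1,2,7-trioxaspiro[5.5]undecan-3-ol
Product: 10 (6S,8R)-8-methyl-1,2,7-trioxaspiro[5.5]undecan-3-yl acetate (C3 anomers)
Conditions: Ac2O, pyridine, DMAP (cat.), CH2Cl2, 0 °C
Reagents that add atoms: acetic anhydride, CC(=O)OC(C)=O
Why: Acylation of the peroxyhemiacetal hydroxyl makes C3 the better leaving-group site while the spiroketal is inert to the mild base, so C6 and C10 are unchanged.

Step 5
Reactants: 11 methyl propanoate
Product: 13 (E)-1-methoxy-1-(trimethylsilyloxy)prop-1-ene, via lithium ester enolate 12 (not isolated)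
Conditions: LiN(iPr)2, THF, −78 °C; then Me3SiCl, −78 °C → rt
Reagents that add atoms: chlorotrimethylsilane, C[Si](C)(C)Cl
Why: Kinetic ester enolisation in THF and O-silylation should give mainly the (E)-silyl ketene acetal, whose geometry carries little weight in the open transition state of step 6.

Step 6
Reactants: 10 (6S,8R)-8-methyl-1,2,7-trioxaspiro[5.5]undecan-3-yl acetate; 13 (E)-1-methoxy-1-(trimethylsilyloxy)prop-1-ene
Product: 14 methyl (2R)-2-[(3S,6S,8R)-8-methyl-1,2,7-trioxaspiro[5.5]undecan-3-yl]propanoate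
Conditions: Me3SiOTf (10 mol%), CH2Cl2, −78 °C
Reagents that add atoms: none
Why: This is a Mukaiyama-type substitution of a 1,2-dioxan-3-yl acetate through the C3 peroxycarbenium ion, in which the acetate ionises before the spiroketal (whose opening is undone by internal return), the nucleophile enters axially and anti to the pseudoaxial C6–O(oxane) bond so that (6S) is translated into (3S), and the extended antiperiplanar open transition state with the C2 methyl turned away from C4 should give the 2,3-syn (2R) ester.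

Step 7
Reactants: 14 methyl (2R)-2-[(3S,6S,8R)-8-methyl-1,2,7-trioxaspiro[5.5]undecan-3-yl]propanoate
Product: 15 methyl (2R)-2-[(3S,6R)-6-[(4R)-4-hydroxypentyl]-6-methyl-1,2-dioxan-3-yl]propanoate
Conditions: AlMe3 (3–4 equiv), CH2Cl2, −78 → −20 °C; aq. potassium sodium tartrate
Reagents that add atoms: trimethylaluminium, C[Al](C)C
Why: Proposed new method: AlMe3 should bind the more basic oxane oxygen and ionise C6–O(oxane) to a tertiary peroxycarbenium ion (C6=O1+) inside intact ring A; a second AlMe3 then delivers methyl anti to the departing oxygen along the axial trajectory of the half-chair that holds the C3 side chain pseudoequatorial, which places CH3 cis to that side chain (6R) and frees the C10 hydroxyl. The closest known reaction types are the AlMe3 opening and C-methylation of spiroketals and cyclic ketals, and the substitution of 3-alkoxy-1,2-dioxanes and 1,2-dioxolanes by allylsilanes or silyl ketene acetals via peroxycarbenium ions.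

Step 8
Reactants: 15 methyl (2R)-2-[(3S,6R)-6-[(4R)-4-hydroxypentyl]-6-methyl-1,2-dioxan-3-yl]propanoate
Product: 16 methyl (2R)-2-[(3S,6R)-6-methyl-6-(4-oxopentyl)-1,2-dioxan-3-yl]propanoate
Conditions: Dess–Martin periodinane, pyridine, CH2Cl2, 0 °C
Reagents that add atoms: none
Why: Dess–Martin oxidation under neutral conditions turns the relay carbinol, whose stereochemical task is done, into the methyl ketone without attacking the O–O bond.

Step 9
Reactants: 16 methyl (2R)-2-[(3S,6R)-6-methyl-6-(4-oxopentyl)-1,2-dioxan-3-yl]propanoate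
Product: 18 methyl (2R)-2-[(3S,6R)-6-methyl-6-[4-(trifluoromethylsulfonyloxy)pent-4-en-1-yl]-1,2-dioxan-3-yl]propanoate, via potassium enolate 17 (not isolated)
Conditions: KN(SiMe3)2 (1.05 equiv) added to 16 and N-(5-chloropyridin-2-yl)bis(trifluoromethanesulfonimide), THF, −78 °C
Reagents that add atoms: N-(5-chloropyridin-2-yl)bis(trifluoromethanesulfonimide), O=S(=O)(N(c1ccc(Cl)cn1)S(=O)(=O)C(F)(F)F)C(F)(F)F
Why: Kinetic deprotonation at the ketone methyl group, which is more acidic and less hindered than the branched ester α-position, with in-situ O-triflation gives the 1,1-disubstituted enol triflate, so C2 is not enolised and β-elimination of the peroxide is avoided.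

Step 10
Reactants: 19 β-cyclocitral (2,6,6-trimethylcyclohex-1-ene-1-carbaldehyde)
Product: 20 β-cyclogeraniol ((2,6,6-trimethylcyclohex-1-en-1-yl)methanol)
Conditions: NaBH4, MeOH, 0 °C
Reagents that add atoms: none
Why: Borohydride 1,2-reduction of the hindered enal gives the allylic alcohol needed for directed epoxidation.

Step 11
Reactants: 20 β-cyclogeraniol
Product: 21 [(1S,6S)-2,2,6-trimethyl-7-oxabicyclo[4.1.0]heptan-1-yl]methanol
Conditions: Ti(OiPr)4 (20 mol%), L-(+)-diethyl tartrate (24 mol%), t-BuOOH, 4 Å MS, CH2Cl2, −20 °C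
Reagents that add atoms: tert-butyl hydroperoxide, CC(C)(C)OO
Why: In this Sharpless asymmetric epoxidation the L-(+)-tartrate titanium complex delivers oxygen to the face of the allylic alkene that gives the (1S,6S)-epoxide, which fixes the C13–O bond of the target.

Step 12
Reactants: 21 [(1S,6S)-2,2,6-trimethyl-7-oxabicyclo[4.1.0]heptan-1-yl]methanol
Product: 22 (1R,6S)-2,2,6-trimethyl-7-oxabicyclo[4.1.0]heptane-1-carbaldehyde
Conditions: Pr4N[RuO4] (5 mol%), N-methylmorpholine N-oxide, 4 Å MS, CH2Cl2, rt
Reagents that add atoms: none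
Why: Ley–Griffith oxidation gives the non-enolisable epoxy aldehyde under neutral conditions that spare the acid-sensitive tetrasubstituted epoxide.

Step 13
Reactants: 22 (1R,6S)-2,2,6-trimethyl-7-oxabicyclo[4.1.0]heptane-1-carbaldehyde
Product: 23 (1R,6S)-1-ethenyl-2,2,6-trimethyl-7-oxabicyclo[4.1.0]heptane
Conditions: MePPh3Br, KOtBu, THF, 0 °C
Reagents that add atoms: methyltriphenylphosphonium bromide, C[P+](c1ccccc1)(c1ccccc1)c1ccccc1.[Br-]
Why: Wittig methylenation adds C11, and the quaternary α-carbon C13 cannot epimerise.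

Step 14
Reactants: 23 (1R,6S)-1-ethenyl-2,2,6-trimethyl-7-oxabicyclo[4.1.0]heptane
Product: 24 (1R)-1-ethenyl-2,2-dimethyl-6-methylidenecyclohexan-1-ol
Conditions: LiNEt2 (from Et2NH, n-BuLi), Et2O–hexane, 0 °C → reflux
Reagents that add atoms: none
Why: In this base-induced epoxide-to-allylic-alcohol isomerisation (syn β-elimination) only C14 has neighbours with β-hydrogens, the amide should take the least hindered methyl hydrogen, the C14–O bond breaks, and the C13–O bond keeps its configuration.

Step 15
Reactants: 24 (1R)-1-ethenyl-2,2-dimethyl-6-methylidenecyclohexan-1-ol; 18 enol triflate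
Product: 26 target CNP0185522.3, via alkyl(disiamyl)borane borinate 25 (not isolated)
Conditions: disiamylborane (2.2 equiv, from BH3·SMe2 and 2-methylbut-2-ene), THF, 0 °C; then 18, PdCl2(dppf) (10 mol%), AsPh3, Cs2CO3, DMF–H2O, rt
Reagents that add atoms: none
Why: The hindered dialkylborane should hydroborate the monosubstituted vinyl group much faster than the 1,1-disubstituted ring methylidene next to a quaternary carbon, and B-alkyl Suzuki–Miyaura coupling with the enol triflate under mild carbonate conditions forms C10–C11 without creating or touching a stereocentre.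

Compound list
1 | cyclobutanone | O=C1CCC1 | starting material
2 | lithium cyclobut-1-en-1-olate | [Li+].[O-]C1=CCC1 | intermediate
3 | cyclobut-1-en-1-yl trifluoromethanesulfonate | O=S(=O)(OC1=CCC1)C(F)(F)F | intermediate
4 | (2R)-pent-4-en-2-ol | C[C@@H](O)CC=C | starting material
5 | 9-[(4R)-4-(9-borabicyclo[3.3.1]nonan-9-yloxy)pentyl]-9-borabicyclo[3.3.1]nonane | C[C@@H](OB1C2CCCC1CCC2)CCCB1C2CCCC1CCC2 | intermediate
6 | (2R)-5-(cyclobut-1-en-1-yl)pentan-2-ol | C[C@@H](O)CCCC1=CCC1 | intermediate
7 | carbonyl oxide of (8R)-8-hydroxy-4-oxononanal (oxide on C6) | C[C@@H](O)CCCC(=[O+][O-])CCC=O | intermediate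
8 | 3-[(6R)-2-hydroperoxy-6-methyloxan-2-yl]propanal | C[C@@H]1CCCC(CCC=O)(OO)O1 | intermediate
9 | (6S,8R)-8-methyl-1,2,7-trioxaspiro[5.5]undecan-3-ol | C[C@@H]1CCC[C@@]2(O1)CCC(O)OO2 | intermediate
10 | (6S,8R)-8-methyl-1,2,7-trioxaspiro[5.5]undecan-3-yl acetate | C[C@@H]1CCC[C@@]2(O1)CCC(OC(C)=O)OO2 | intermediate
11 | methyl propanoate | CCC(=O)OC | starting material
12 | lithium (Z)-1-methoxyprop-1-en-1-olate | [Li+].C/C=C(/[O-])OC | intermediate
13 | (E)-1-methoxy-1-(trimethylsilyloxy)prop-1-ene | C/C=C(/O[Si](C)(C)C)OC | intermediate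
14 | methyl (2R)-2-[(3S,6S,8R)-8-methyl-1,2,7-trioxaspiro[5.5]undecan-3-yl]propanoate | C[C@@H]1CCC[C@@]2(O1)CC[C@@H]([C@@H](C)C(=O)OC)OO2 | intermediate
15 | methyl (2R)-2-[(3S,6R)-6-[(4R)-4-hydroxypentyl]-6-methyl-1,2-dioxan-3-yl]propanoate | C[C@@H](O)CCC[C@]1(C)CC[C@@H]([C@@H](C)C(=O)OC)OO1 | intermediate
16 | methyl (2R)-2-[(3S,6R)-6-methyl-6-(4-oxopentyl)-1,2-dioxan-3-yl]propanoate | CC(=O)CCC[C@]1(C)CC[C@@H]([C@@H](C)C(=O)OC)OO1 | intermediate
17 | potassium enolate of 16 (terminal) | [K+].C=C([O-])CCC[C@]1(C)CC[C@@H]([C@@H](C)C(=O)OC)OO1 | intermediate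
18 | methyl (2R)-2-[(3S,6R)-6-methyl-6-[4-(trifluoromethylsulfonyloxy)pent-4-en-1-yl]-1,2-dioxan-3-yl]propanoate | C=C(OS(=O)(=O)C(F)(F)F)CCC[C@]1(C)CC[C@@H]([C@@H](C)C(=O)OC)OO1 | intermediate
19 | β-cyclocitral | CC1=C(C=O)C(C)(C)CCC1 | starting material
20 | β-cyclogeraniol | CC1=C(CO)C(C)(C)CCC1 | intermediate
21 | [(1S,6S)-2,2,6-trimethyl-7-oxabicyclo[4.1.0]heptan-1-yl]methanol | OC[C@]12O[C@@]1(C)CCCC2(C)C | intermediate
22 | (1R,6S)-2,2,6-trimethyl-7-oxabicyclo[4.1.0]heptane-1-carbaldehyde | O=C[C@]12O[C@@]1(C)CCCC2(C)C | intermediate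
23 | (1R,6S)-1-ethenyl-2,2,6-trimethyl-7-oxabicyclo[4.1.0]heptane | C=C[C@]12O[C@@]1(C)CCCC2(C)C | intermediate
24 | (1R)-1-ethenyl-2,2-dimethyl-6-methylidenecyclohexan-1-ol | C=C[C@]1(O)C(=C)CCCC1(C)C | intermediate
25 | [2-[(1R)-1-[bis(3-methylbutan-2-yl)boranyloxy]-2,2-dimethyl-6-methylidenecyclohexyl]ethyl]bis(3-methylbutan-2-yl)borane | CC(C)C(C)B(CC[C@]1(OB(C(C)C(C)C)C(C)C(C)C)C(=C)CCCC1(C)C)C(C)C(C)C | intermediate
26 | methyl (2R)-2-[(3S,6R)-6-[6-[(1R)-1-hydroxy-2,2-dimethyl-6-methylidenecyclohexyl]-4-methylidenehexyl]-6-methyl-1,2-dioxan-3-yl]propanoate (CNP0185522.3) | C=C(CCC[C@]1(C)CC[C@@H]([C@@H](C)C(=O)OC)OO1)CC[C@]1(O)C(=C)CCCC1(C)C | target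

Total step count: 15. Longest linear sequence: 9 steps (1, 2, 3, 4, 6, 7, 8, 9, 15).

Steps most likely to fail

**1. Step 7.** Methyl could be transferred to a peroxide oxygen. The C6–O1 bond could ionise instead of the C6–O(oxane) bond, which would open ring A. Delivery from the aluminium still bound to the departing oxygen would erode the facial selectivity.

The fallback uses known chemistry only. It sets out from 4, returns at 15, and places the C6 methyl group before the peroxide is made.
- Silylation of 4 (t-BuMe2SiCl, imidazole) gives the silyl ether F1.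
- Cross-metathesis with but-3-en-2-one (second-generation Hoveyda–Grubbs catalyst) gives the enone F2.
- Hydrogenation (H2, Pd/C) gives the methyl ketone F3.
- Spiroannulation with cyclopropyldiphenylsulfonium tetrafluoroborate and KOH gives the oxaspiropentane F4, which LiBF4 rearranges to the 2,2-disubstituted cyclobutanone F5.
- NaBH4 gives the cyclobutanol F6.
- The known oxidative ring expansion of secondary cyclobutanols (Co(acac)2 cat., O2, toluene, 40 °C) gives the 1,2-dioxan-3-ol F7. It runs through the alkoxy radical, β-scission to the tertiary C6 radical, O2 capture and hemiacetal closure.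
- Acetylation gives the acetate F8, and 13 with Me3SiOTf gives the silyl-protected ester F9.
- HF·pyridine then returns 15.

In this variant C6 stems from a planar radical and ring A has no conformational bias. It therefore trades stereocontrol for precedent and relies on chromatographic separation of the diastereomers, which the (R)-silyloxy centre makes distinguishable.

**2. Step 6.** Ionisation at the spiroketal carbon may compete with that of the acetate, and the simple diastereoselection at C2 may be low.

The fallback sets out from 10, returns at 14, and sets C2 by an allylsilane SE2′ reaction instead of an ester enolate equivalent.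
- (E)-But-2-en-1-yltrimethylsilane with SnCl4 or Me3SiOTf at −78 °C should give the syn crotylation product F10 by the same axial attack at C3.
- Ozonolysis of the vinyl group (O3, CH2Cl2, −78 °C; Me2S) gives the aldehyde F11.
- Pinnick oxidation (NaClO2, NaH2PO4, 2-methylbut-2-ene) gives the acid F12.
- Me3SiCHN2 in MeOH–toluene gives 14.

**3. Step 15.** The ring methylidene may be hydroborated in competition. Boron-to-palladium transfer from the hindered borane may be slow. The peroxide may decay under base or arsine/phosphine during a long coupling.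

The fallback sets out from 23, returns at 26, and hydroborates before the ring methylidene exists.
- 9-BBN-H, then NaBO3, gives the epoxy alcohol F13.
- Excess LiNEt2 gives the diol F14.
- I2, PPh3 and imidazole give the primary iodide F15.
- Me3SiOTf and 2,6-lutidine give the silyl ether F16.
- Zn dust with LiCl in THF gives the alkylzinc iodide F17.
- Negishi coupling with 18 (PdCl2(dppf), THF, rt) gives the silyl ether of the target F18.
- Bu4NF buffered with AcOH gives 26.

Further compounds
F1 | step 7 | tert-butyldimethyl[(2R)-pent-4-en-2-yloxy]silane | C[C@@H](O[Si](C)(C)C(C)(C)C)CC=C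
F2 | step 7 | (3E,6R)-6-(tert-butyldimethylsilyloxy)hept-3-en-2-one | C[C@@H](O[Si](C)(C)C(C)(C)C)C/C=C/C(C)=O
F3 | step 7 | (6R)-6-(tert-butyldimethylsilyloxy)heptan-2-one | C[C@@H](O[Si](C)(C)C(C)(C)C)CCCC(C)=O
F4 | step 7 | 2-methyl-2-[(4R)-4-(tert-butyldimethylsilyloxy)pentyl]-1-oxaspiro[2.2]pentane | C[C@@H](O[Si](C)(C)C(C)(C)C)CCCC1(C)OC12CC2
F5 | step 7 | 2-methyl-2-[(4R)-4-(tert-butyldimethylsilyloxy)pentyl]cyclobutan-1-one | C[C@@H](O[Si](C)(C)C(C)(C)C)CCCC1(C)CCC1=O
F6 | step 7 | 2-methyl-2-[(4R)-4-(tert-butyldimethylsilyloxy)pentyl]cyclobutan-1-ol | C[C@@H](O[Si](C)(C)C(C)(C)C)CCCC1(C)CCC1O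
F7 | step 7 | 6-methyl-6-[(4R)-4-(tert-butyldimethylsilyloxy)pentyl]-1,2-dioxan-3-ol | C[C@@H](O[Si](C)(C)C(C)(C)C)CCCC1(C)CCC(O)OO1
F8 | step 7 | 6-methyl-6-[(4R)-4-(tert-butyldimethylsilyloxy)pentyl]-1,2-dioxan-3-yl acetate | C[C@@H](O[Si](C)(C)C(C)(C)C)CCCC1(C)CCC(OC(C)=O)OO1
F9 | step 7 | methyl (2R)-2-[(3S,6R)-6-methyl-6-[(4R)-4-(tert-butyldimethylsilyloxy)pentyl]-1,2-dioxan-3-yl]propanoate | C[C@@H](O[Si](C)(C)C(C)(C)C)CCC[C@]1(C)CC[C@@H]([C@@H](C)C(=O)OC)OO1
F10 | step 6 | (3S,6S,8R)-3-[(2S)-but-3-en-2-yl]-8-methyl-1,2,7-trioxaspiro[5.5]undecane | C[C@@H]1CCC[C@@]2(O1)CC[C@@H]([C@@H](C)C=C)OO2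
F11 | step 6 | (2R)-2-[(3S,6S,8R)-8-methyl-1,2,7-trioxaspiro[5.5]undecan-3-yl]propanal | C[C@@H]1CCC[C@@]2(O1)CC[C@@H]([C@@H](C)C=O)OO2
F12 | step 6 | (2R)-2-[(3S,6S,8R)-8-methyl-1,2,7-trioxaspiro[5.5]undecan-3-yl]propanoic acid | C[C@@H]1CCC[C@@]2(O1)CC[C@@H]([C@@H](C)C(=O)O)OO2
F13 | step 15 | 2-[(1R,6S)-2,2,6-trimethyl-7-oxabicyclo[4.1.0]heptan-1-yl]ethan-1-ol | OCC[C@]12O[C@@]1(C)CCCC2(C)C
F14 | step 15 | (1R)-1-(2-hydroxyethyl)-2,2-dimethyl-6-methylidenecyclohexan-1-ol | OCC[C@]1(O)C(=C)CCCC1(C)C
F15 | step 15 | (1R)-1-(2-iodoethyl)-2,2-dimethyl-6-methylidenecyclohexan-1-ol | ICC[C@]1(O)C(=C)CCCC1(C)C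
F16 | step 15 | [(1R)-1-(2-iodoethyl)-2,2-dimethyl-6-methylidenecyclohexyl]oxy-trimethylsilane | ICC[C@]1(O[Si](C)(C)C)C(=C)CCCC1(C)C
F17 | step 15 | [2-[(1R)-2,2-dimethyl-6-methylidene-1-(trimethylsilyloxy)cyclohexyl]ethyl]zinc iodide | I[Zn]CC[C@]1(O[Si](C)(C)C)C(=C)CCCC1(C)C
F18 | step 15 | trimethylsilyl ether of 26 at the C13 hydroxyl | C=C(CCC[C@]1(C)CC[C@@H]([C@@H](C)C(=O)OC)OO1)CC[C@]1(O[Si](C)(C)C)C(=C)CCCC1(C)C
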